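The 2(5H)-furanone ring is opened retrosynthetically to an acyclic 2,3-allenoate. The feature exploited is the ring C3=C4 double bond, which bears bromine on C4 and sits next to C5, the carbon bound to ring oxygen O1. Bromolactonisation of methyl 2-[(R)-1-acetoxybutyl]penta-2,3-dienoate (13) forms the O1–C5 and C4–Br bonds, closes the only ring and discards the ester methyl group in one operation, giving 16. The precursor already contains every carbon of the target. It also carries the single stereocentre C1′, which comes from resolved (R)-hex-1-yn-3-ol and whose four bonds stay intact throughout. The C5 methyl group is then raised to the dibromomethylene carbon C6 by bromination–dehydrobromination cycles.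

Key step: step 7

Numbering (also used for the open-chain compounds): O1, C2 (carbonyl), C3, C4, C5 of the furanone, C6 for the carbon on C5, and C1′ for the carbinol carbon of the side chain. In the allenoates C3 bears the ester, C4 is the central carbon and C5 the terminal allene carbon.
Assumption: hex-1-yn-3-ol is counted as commercial only as the racemate, so the route opens with its resolution.
Stereochemical remark: the carbinol centre made in step 3, the allene axis and C5 are carried as mixtures, because all three end in the sp2 carbon C5.
Design remark: the acetate is put on only after the palladium step, since PPh3 and zerovalent palladium attack 2-(1-acyloxyalkyl)allenoates. The ring closure is run water-free to spare the acetate.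

Step 1
Reactants: 1 rac-hex-1-yn-3-ol
Product: 2 (R)-hex-1-yn-3-ol
Conditions: immobilised Candida antarctica lipase B, vinyl acetate, hexane, 30 °C, stopped somewhat beyond half conversion (chiral GC control); filtration, chromatography
Reagents that add atoms: none
Why: Lipase-catalysed kinetic resolution by irreversible transesterification, in which the empirical size rule for secondary alcohols (slim ethynyl in the small pocket, propyl in the large one) predicts acetylation of the S alcohol, so the wanted R alcohol is the slow enantiomer whose purity can be raised by pushing the conversion; this sets C1′ of the target.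

Step 2
Reactants: 2 (R)-hex-1-yn-3-ol
Product: 3 (R)-tert-butyl(hex-1-yn-3-yloxy)dimethylsilane
Conditions: TBSCl, imidazole, DMF, 0 °C to rt
Reagents that add atoms: tert-butyldimethylsilyl chloride, CC(C)(C)[Si](C)(C)Cl
Why: Imidazole-promoted O-silylation of a secondary alcohol leaves the C–O bond and so the configuration untouched, and gives an ether that tolerates acetylide chemistry and the palladium step.

Step 3
Reactants: 3 (R)-tert-butyl(hex-1-yn-3-yloxy)dimethylsilane; 4 acetaldehyde; 5 methyl chloroformate
Product: 8 methyl (5R)-5-(tert-butyldimethylsilyloxy)oct-3-yn-2-yl carbonate (both C2 epimers), via lithium acetylide 6 (not isolated), via lithium alkoxide 7 (not isolated)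
Conditions: n-BuLi, THF, −78 °C; 4, −78 °C; 5, −78 to 0 °C
Reagents that add atoms: acetaldehyde 4, CC=O; methyl chloroformate 5, COC(=O)Cl
Why: Acetylide 1,2-addition to an aldehyde followed by in situ O-acylation of the alkoxide saves one isolation, and the new carbinol centre is formed without control because it later becomes the sp2 carbon C5.

Step 4
Reactants: 8 methyl (5R)-5-(tert-butyldimethylsilyloxy)oct-3-yn-2-yl carbonate; 9 carbon monoxide
Product: 10 methyl 2-[(R)-1-(tert-butyldimethylsilyloxy)butyl]penta-2,3-dienoate (allene axis as a mixture)
Conditions: Pd(PPh3)4 (5 mol %), CO (1–5 bar), MeOH–THF, 45 °C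
Reagents that add atoms: carbon monoxide 9, [C-]#[O+]; methanol, CO
Why: Palladium-catalysed decarboxylative carbonylation of a propargylic carbonate, in which SN2′ oxidative addition of zerovalent palladium places the metal on the alkyne carbon next to C1′ and CO insertion with methanolysis gives the 2,3-dienoate, the silyl ether being inert where an acyloxy group would be expelled.

Step 5
Reactants: 10 methyl 2-[(R)-1-(tert-butyldimethylsilyloxy)butyl]penta-2,3-dienoate
Product: 11 methyl 2-[(R)-1-hydroxybutyl]penta-2,3-dienoate (allene axis as a mixture)
Conditions: HF·pyridine, pyridine–THF, 0 °C to rt, polyethylene flask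
Reagents that add atoms: none
Why: Fluoride-driven Si–O cleavage in a pyridine-buffered, weakly acidic medium spares the base-sensitive allenoate and the ester and does not touch the C1′–O bond, so the configuration is retained.

Step 6
Reactants: 11 methyl 2-[(R)-1-hydroxybutyl]penta-2,3-dienoate; 12 acetic anhydride
Product: 13 methyl 2-[(R)-1-acetoxybutyl]penta-2,3-dienoate (allene axis as a mixture)
Conditions: Ac2O, pyridine, CH2Cl2, 0 °C to rt, no DMAP
Reagents that add atoms: acetic anhydride 12, CC(=O)OC(C)=O
Why: Pyridine-promoted O-acetylation with retention at C1′, run without strongly nucleophilic catalysts because Lewis bases add to the central allene carbon of 2-(1-acyloxyalkyl)allenoates and expel the carboxylate.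

Step 7
Reactants: 13 methyl 2-[(R)-1-acetoxybutyl]penta-2,3-dienoate; 14 copper dibromide
Product: 16 (R)-1-(4-bromo-5-methyl-2-oxo-2,5-dihydrofuran-3-yl)butyl acetate (both C5 epimers), via methoxyfuranylium bromide 15 (not isolated)
Conditions: CuBr2 (2.5 equiv), dry MeCN, 60 °C, N2
Reagents that add atoms: copper dibromide 14, Br[Cu]Br
Why: CuBr2 (divalent copper) hands an electrophilic bromine to the central carbon C4 through the allene's C4=C5 π bond, the one not conjugated with the ester, while the ester carbonyl oxygen, which lies in the plane of that π bond, bonds to the terminal carbon C5 and gives the cyclic oxonium salt 15. Bromide then removes the O-methyl group by SN2 displacement (methyl is the ester alkyl group lost most easily in this way), which frees the lactone carbonyl, and the two CuBr2 consumed end as CuBr (monovalent copper), which MeCN stabilises. The closest known reaction type is the halolactonisation of 2,3-allenoic acids and esters with CuBr2, Br2 or NBS to 4-halofuran-2(5H)-ones. The single ring closes in the 5-endo-trig mode with respect to the activated double bond, which is easy here because the attacked orbital points towards the oxygen. The new stereocentre C5 has no controlling element (the allene axis of 13 is already a mixture) and needs none, since C5 becomes sp2 in step 8, and C1′ takes no part. The step needs bromine on the central carbon and closure through the ester oxygen: the first follows from the methyl-bearing terminus carrying the positive charge and from the five-membered geometry, the second from the acetate cap, which makes the C1′ oxygen non-nucleophilic (its carbonyl oxygen could reach C5 only through a seven-membered ring), and the water-free medium protects that acetate from hydrolysis.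

Step 8
Reactants: 16 (R)-1-(4-bromo-5-methyl-2-oxo-2,5-dihydrofuran-3-yl)butyl acetate
Product: 18 (R)-1-(4-bromo-5-methylidene-2-oxo-2,5-dihydrofuran-3-yl)butyl acetate, via tertiary C5 bromide 17 (not isolated)
Conditions: NBS (1.05 equiv), AIBN (cat.), PhCF3, 85 °C; cool, filter off succinimide; Et3N, 0 °C to rt
Reagents that add atoms: N-bromosuccinimide, O=C1CCC(=O)N1Br (its bromine enters 17 and leaves again on elimination)
Why: Wohl–Ziegler bromination followed by dehydrobromination, in which the bromine atom should abstract the ring C5–H (held parallel to the enoate π system, flanked by O1, giving a furanyloxy-type radical) rather than C1′–H (kept near the ring plane by allylic 1,3-strain), and Et3N then removes HBr from the tertiary bromide towards its only β-hydrogens, those of the methyl group.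

Step 9
Reactants: 18 (R)-1-(4-bromo-5-methylidene-2-oxo-2,5-dihydrofuran-3-yl)butyl acetate; 19 bromine
Product: 21 (R)-1-[(5Z)-4-bromo-5-(bromomethylidene)-2-oxo-2,5-dihydrofuran-3-yl]butyl acetate, via tribromide 20 (not isolated)
Conditions: Br2 (1.05 equiv), CH2Cl2, 0 °C; then Et3N, 0 °C
Reagents that add atoms: bromine 19, BrBr
Why: Electrophilic bromine addition picks the electron-rich exocyclic enol-ester bond C5=C6 over the tetrasubstituted, acceptor-bound C3=C4 bond, and E2 loss of C6–H and C5–Br should favour the Z alkene with C6–Br turned away from C4–Br, although either geometry serves in step 10.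

Step 10
Reactants: 21 (R)-1-[(5Z)-4-bromo-5-(bromomethylidene)-2-oxo-2,5-dihydrofuran-3-yl]butyl acetate; 19 bromine
Product: 23 (R)-1-[4-bromo-5-(dibromomethylidene)-2-oxo-2,5-dihydrofuran-3-yl]butyl acetate, via tetrabromide 22 (not isolated)
Conditions: Br2 (1.5 equiv), CHCl3, rt to 45 °C; excess Br2 purged with N2; CH2Cl2, Et3N, 0 °C
Reagents that add atoms: bromine 19, BrBr
Why: A second bromine addition–dehydrobromination cycle of the same type, slower because the alkene now bears bromine (hence excess Br2 and gentle warming), after which the acidic CHBr2 hydrogen and C5–Br are lost by E2 elimination to give the dibromomethylene group with C1′ untouched.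

Compound list
1 | rac-hex-1-yn-3-ol | CCCC(O)C#C | starting material
2 | (R)-hex-1-yn-3-ol | CCC[C@@H](O)C#C | intermediate
3 | (R)-tert-butyl(hex-1-yn-3-yloxy)dimethylsilane | CCC[C@@H](O[Si](C)(C)C(C)(C)C)C#C | intermediate
4 | acetaldehyde | CC=O | starting material
5 | methyl chloroformate | COC(=O)Cl | starting material
6 | lithium acetylide of 3 | CCC[C@@H](O[Si](C)(C)C(C)(C)C)C#C[Li] | intermediate
7 | lithium (5R)-5-(tert-butyldimethylsilyloxy)oct-3-yn-2-olate (both C2 epimers) | CCC[C@@H](O[Si](C)(C)C(C)(C)C)C#CC(C)O[Li] | intermediate
8 | methyl (5R)-5-(tert-butyldimethylsilyloxy)oct-3-yn-2-yl carbonate (both C2 epimers) | CCC[C@@H](O[Si](C)(C)C(C)(C)C)C#CC(C)OC(=O)OC | intermediate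
9 | carbon monoxide | [C-]#[O+] | starting material
10 | methyl 2-[(R)-1-(tert-butyldimethylsilyloxy)butyl]penta-2,3-dienoate (axis mixture) | CCC[C@@H](O[Si](C)(C)C(C)(C)C)C(C(=O)OC)=C=CC | intermediate
11 | methyl 2-[(R)-1-hydroxybutyl]penta-2,3-dienoate (axis mixture) | CCC[C@@H](O)C(C(=O)OC)=C=CC | intermediate
12 | acetic anhydride | CC(=O)OC(C)=O | starting material
13 | methyl 2-[(R)-1-acetoxybutyl]penta-2,3-dienoate (axis mixture) | CCC[C@@H](OC(C)=O)C(C(=O)OC)=C=CC | intermediate
14 | copper dibromide | Br[Cu]Br | starting material
15 | 3-[(R)-1-acetoxybutyl]-4-bromo-2-methoxy-5-methyl-5H-furan-1-ium bromide (both C5 epimers) | CCC[C@@H](OC(C)=O)C1=C(Br)C(C)[O+]=C1OC.[Br-] | intermediate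
16 | (R)-1-(4-bromo-5-methyl-2-oxo-2,5-dihydrofuran-3-yl)butyl acetate (both C5 epimers) | CCC[C@@H](OC(C)=O)C1=C(Br)C(C)OC1=O | intermediate
17 | (R)-1-(4,5-dibromo-5-methyl-2-oxo-2,5-dihydrofuran-3-yl)butyl acetate (both C5 epimers) | CCC[C@@H](OC(C)=O)C1=C(Br)C(C)(Br)OC1=O | intermediate
18 | (R)-1-(4-bromo-5-methylidene-2-oxo-2,5-dihydrofuran-3-yl)butyl acetate | CCC[C@@H](OC(C)=O)C1=C(Br)C(=C)OC1=O | intermediate
19 | bromine | BrBr | starting material
20 | (R)-1-[4,5-dibromo-5-(bromomethyl)-2-oxo-2,5-dihydrofuran-3-yl]butyl acetate (both C5 epimers) | CCC[C@@H](OC(C)=O)C1=C(Br)C(Br)(CBr)OC1=O | intermediate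
21 | (R)-1-[(5Z)-4-bromo-5-(bromomethylidene)-2-oxo-2,5-dihydrofuran-3-yl]butyl acetate | CCC[C@@H](OC(C)=O)C1=C(Br)/C(=C/Br)OC1=O | intermediate
22 | (R)-1-[4,5-dibromo-5-(dibromomethyl)-2-oxo-2,5-dihydrofuran-3-yl]butyl acetate (both C5 epimers) | CCC[C@@H](OC(C)=O)C1=C(Br)C(Br)(C(Br)Br)OC1=O | intermediate
23 | (R)-1-[4-bromo-5-(dibromomethylidene)-2-oxo-2,5-dihydrofuran-3-yl]butyl acetate | CCC[C@@H](OC(C)=O)C1=C(Br)C(=C(Br)Br)OC1=O | target

Total step count: 10. Longest linear sequence: 10 steps (1 to 23).

Steps most likely to fail

Step 7 (key step). Three things may go wrong. Demethylation of the cyclic oxonium salt may be sluggish. The allylic acetate may be displaced by bromide or lost on heating. Bromine may simply add across the distal allene bond without ring closure. The fallback sets out from 11 and comes back at 16. It closes the ring from the free carboxylic acid, so that no heat, no copper salt and no dealkylation are needed. LiOH in THF–water at 0 °C to rt should saponify 11 to (R)-2-(1-hydroxybutyl)penta-2,3-dienoic acid F1. Ac2O/pyridine, followed by aqueous cleavage of the mixed anhydride, should give 2-[(R)-1-acetoxybutyl]penta-2,3-dienoic acid F2. NBS in MeCN at 0 °C then effects the known bromolactonisation of a 2,3-allenoic acid and delivers 16.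

Step 8. Hydrogen abstraction at C1′ may compete with abstraction at C5, costing material and eroding configuration, and the product may be brominated further. The fallback sets out from 10 and comes back at 18. It replaces the radical abstraction by a polar C5 bromination through a 2-silyloxyfuran. This is run in the silyl ether series, because an electron-rich furan would push out a C1′ acetate but not a silyloxy group.
- LiOH in THF–water should turn 10 into 2-[(R)-1-(tert-butyldimethylsilyloxy)butyl]penta-2,3-dienoic acid F3.
- NBS in MeCN should close it to 4-bromo-3-[(R)-1-(tert-butyldimethylsilyloxy)butyl]-5-methylfuran-2(5H)-one F4.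
- TBSOTf/Et3N in CH2Cl2 at 0 °C gives 4-bromo-2-(tert-butyldimethylsilyloxy)-3-[(R)-1-(tert-butyldimethylsilyloxy)butyl]-5-methylfuran F5.
- NBS in THF at −78 °C attacks C5 of the furan to give 4,5-dibromo-3-[(R)-1-(tert-butyldimethylsilyloxy)butyl]-5-methylfuran-2(5H)-one F6.
- Et3N removes HBr from it to give 4-bromo-3-[(R)-1-(tert-butyldimethylsilyloxy)butyl]-5-methylidenefuran-2(5H)-one F7.
- HF·pyridine frees 4-bromo-3-[(R)-1-hydroxybutyl]-5-methylidenefuran-2(5H)-one F8, and Ac2O/pyridine gives 18.

Step 1. The enzyme may discriminate only modestly between the ethynyl and propyl groups, so that high enantiopurity is paid for with much material. The fallback sets out from 1 and comes back at 2. It replaces the resolution by an enantioconvergent oxidation and asymmetric reduction. Jones oxidation (CrO3, aqueous H2SO4, acetone, 0 °C) should give hex-1-yn-3-one F9. Midland reduction with B-isopinocampheyl-9-BBN derived from (+)-α-pinene (neat or THF, rt, ethanolamine work-up) treats the alkynyl group as the small substituent. It should therefore deliver hydride to the face that gives 2.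

Further compounds
F1 | step 7 | (R)-2-(1-hydroxybutyl)penta-2,3-dienoic acid (axis mixture) | CCC[C@@H](O)C(C(=O)O)=C=CC
F2 | step 7 | 2-[(R)-1-acetoxybutyl]penta-2,3-dienoic acid (axis mixture) | CCC[C@@H](OC(C)=O)C(C(=O)O)=C=CC
F3 | step 8 | 2-[(R)-1-(tert-butyldimethylsilyloxy)butyl]penta-2,3-dienoic acid (axis mixture) | CCC[C@@H](O[Si](C)(C)C(C)(C)C)C(C(=O)O)=C=CC
F4 | step 8 | 4-bromo-3-[(R)-1-(tert-butyldimethylsilyloxy)butyl]-5-methylfuran-2(5H)-one (both C5 epimers) | CCC[C@@H](O[Si](C)(C)C(C)(C)C)C1=C(Br)C(C)OC1=O
F5 | step 8 | 4-bromo-2-(tert-butyldimethylsilyloxy)-3-[(R)-1-(tert-butyldimethylsilyloxy)butyl]-5-methylfuran | CCC[C@@H](O[Si](C)(C)C(C)(C)C)c1c(Br)c(C)oc1O[Si](C)(C)C(C)(C)C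
F6 | step 8 | 4,5-dibromo-3-[(R)-1-(tert-butyldimethylsilyloxy)butyl]-5-methylfuran-2(5H)-one (both C5 epimers) | CCC[C@@H](O[Si](C)(C)C(C)(C)C)C1=C(Br)C(C)(Br)OC1=O
F7 | step 8 | 4-bromo-3-[(R)-1-(tert-butyldimethylsilyloxy)butyl]-5-methylidenefuran-2(5H)-one | CCC[C@@H](O[Si](C)(C)C(C)(C)C)C1=C(Br)C(=C)OC1=O
F8 | step 8 | 4-bromo-3-[(R)-1-hydroxybutyl]-5-methylidenefuran-2(5H)-one | CCC[C@@H](O)C1=C(Br)C(=C)OC1=O
F9 | step 1 | hex-1-yn-3-one | CCCC(=O)C#C
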